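**Retrosynthesis**
- Kanzonol X comes from global removal of three MOM groups on the chroman (20). The pyran ring is closed just before this, by intramolecular Mitsunobu O-alkylation of an A-ring phenol onto a primary alcohol (18 → 19 → 20).
- The C3 stereocentre and the C3–C4 bond are made in one late step. A sodium enolate of the B-ring arylacetyl (R)-oxazolidinone imide (16) is alkylated with the A-ring benzyl bromide (9).
- Both aryl fragments are built from resorcinol, with the prenyl group placed between the two oxygens. Fragment 9 uses Vilsmeier formylation, a Claisen rearrangement and a cross-metathesis. Fragment 16 uses directed ortho-lithiation/prenylation, bromination, formylation and a one-carbon homologation.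
- Order of ring formation: both benzene rings are carried in from the fragments, and the pyran ring is closed after the coupling.

Assumption: the Z-Na-enolate of the arylacetyl imide is alkylated anti to the auxiliary benzyl group, so the (R)-auxiliary gives the (R) centre (CIP: CH2O/C=O > aryl > CH2Ar).

## Fragment A: benzyl bromide 9

**Step 1**
Reactants: 1 resorcinol
Product: 2 2,4-dihydroxybenzaldehyde
Conditions: POCl3, DMF, MeCN, 0 °C → rt; then aq. NaOAc/H2O
Reagents that add atoms: DMF, CN(C)C=O (formyl carbon); H2O, O (carbonyl oxygen)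
Why: Vilsmeier–Haack formylation goes para to one OH and ortho to the other, giving the 2,4-isomer.

**Step 2**
Reactants: 2
Product: 3 2-hydroxy-4-(methoxymethoxy)benzaldehyde
Conditions: MOMCl, iPr2NEt, CH2Cl2, 0 °C
Reagents that add atoms: MOMCl, ClCOC
Why: The 4-OH is more acidic than the 2-OH, which is hydrogen-bonded to the CHO, so protection is regioselective.

**Step 3**
Reactants: 3
Product: 4 2-(allyloxy)-4-(methoxymethoxy)benzaldehyde
Conditions: allyl bromide, K2CO3, acetone, 60 °C
Reagents that add atoms: allyl bromide, BrCC=C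
Why: Williamson O-allylation of the remaining phenol.

**Step 4**
Reactants: 4
Product: 5 3-allyl-2-hydroxy-4-(methoxymethoxy)benzaldehyde
Conditions: PhNEt2, 200 °C (microwave), 1 h
Reagents that add atoms: none
Why: Aromatic Claisen [3,3] rearrangement. C1 carries the CHO, so the only free ortho position is C3, between the two oxygens, which places the future prenyl carbon exactly there.

**Step 5**
Reactants: 5
Product: 6 3-allyl-2-(tert-butyldimethylsilyloxy)-4-(methoxymethoxy)benzaldehyde
Conditions: TBSCl, imidazole, DMF, 50 °C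
Reagents that add atoms: TBSCl, C[Si](C)(Cl)C(C)(C)C
Why: This oxygen becomes O1 of the chroman. A silyl ether lets it be unmasked later without touching the MOM groups.

**Step 6**
Reactants: 6
Product: 7 2-(TBSO)-4-(MOMO)-3-(3-methylbut-2-enyl)benzaldehyde
Conditions: 2-methylbut-2-ene (20 equiv), Grubbs II (5 mol%), CH2Cl2, 40 °C, sealed tube
Reagents that add atoms: 2-methylbut-2-ene, CC=C(C)C (supplies the =CMe2 terminus)
Why: Olefin cross-metathesis with a trisubstituted partner converts the terminal allyl into prenyl. The aldehyde, MOM and aryl silyl ether are inert.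

**Step 7**
Reactants: 7
Product: 8 [2-(TBSO)-4-(MOMO)-3-prenylphenyl]methanol
Conditions: NaBH4, THF/EtOH, 0 °C, 20 min
Reagents that add atoms: none
Why: Chemoselective aldehyde reduction. The prenyl alkene, MOM ether and hindered aryl TBS ether survive.

**Step 8**
Reactants: 8
Product: 9 2-(TBSO)-4-(MOMO)-3-prenylbenzyl bromide
Conditions: CBr4, PPh3, CH2Cl2, 0 °C, 30 min; used crude immediately
Reagents that add atoms: CBr4, BrC(Br)(Br)Br (supplies Br)
Why: Appel bromination under neutral conditions. The electron-rich benzyl bromide is labile, so it is not stored.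

## Fragment B: arylacetyl imide 16

**Step 9**
Reactants: 1 resorcinol
Product: 10 1,3-bis(methoxymethoxy)benzene
Conditions: NaH (2.2 equiv), MOMCl (2.2 equiv), THF/DMF, 0 °C → rt
Reagents that add atoms: MOMCl, ClCOC
Why: Double O-MOM protection gives a strong cooperative ortho-directing array for lithiation.

**Step 10**
Reactants: 10
Product: 11 2-prenyl-1,3-bis(methoxymethoxy)benzene
Conditions: n-BuLi, THF, 0 °C; then CuI (10 mol%), prenyl bromide, −78 °C → rt
Reagents that add atoms: prenyl bromide, BrCC=C(C)C
Why: Directed ortho-metalation occurs at C2, between the two OMOM groups. Cu catalysis favours SN2 over SN2′ alkylation.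

**Step 11**
Reactants: 11
Product: 12 1-bromo-2,4-bis(methoxymethoxy)-3-prenylbenzene
Conditions: NBS (1.0 equiv), MeCN, −20 → 0 °C, dark
Reagents that add atoms: NBS, BrN1C(=O)CCC1=O (supplies Br)
Why: Electrophilic bromination at C4/C6 (equivalent), ortho to one OMOM and para to the other. The arene is far more nucleophilic than the prenyl alkene in the absence of an added nucleophile, so aromatic substitution wins.

**Step 12**
Reactants: 12
Product: 13 2,4-bis(methoxymethoxy)-3-prenylbenzaldehyde
Conditions: n-BuLi, THF, −78 °C, 15 min; then DMF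
Reagents that add atoms: DMF, CN(C)C=O (formyl carbon)
Why: Bromine–lithium exchange is much faster than deprotonation at −78 °C; the aryllithium is formylated by DMF.

**Step 13**
Reactants: 13
Product: 14 [2,4-bis(methoxymethoxy)-3-prenylphenyl]acetonitrile
Conditions: TosMIC, t-BuOK, DME/EtOH, −10 °C → rt
Reagents that add atoms: TosMIC, Cc1ccc(cc1)S(=O)(=O)C[N+]#[C-] (supplies the nitrile C and N)
Why: van Leusen reductive cyanation is a one-carbon homologation of the aldehyde under basic conditions that MOM and prenyl tolerate.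

**Step 14**
Reactants: 14
Product: 15 [2,4-bis(methoxymethoxy)-3-prenylphenyl]acetic acid
Conditions: KOH, ethylene glycol/H2O, 130 °C; then cold aq. citric acid to pH 4–5
Reagents that add atoms: H2O, O (carboxyl oxygens)
Why: Base hydrolysis of the nitrile. MOM ethers are base-stable, and a weak acid quench avoids acetal cleavage.

**Step 15**
Reactants: 15
Product: 16 (R)-4-benzyl-3-{[2,4-bis(methoxymethoxy)-3-prenylphenyl]acetyl}oxazolidin-2-one
Conditions: PivCl, Et3N, THF, −20 °C; then lithiated (R)-4-benzyloxazolidin-2-one (n-BuLi, THF, −78 °C), → 0 °C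
Reagents that add atoms: (R)-4-benzyloxazolidin-2-one, O=C1N[C@H](Cc2ccccc2)CO1 (chiral auxiliary, removed and recovered in step 17)
Why: Acylation through the mixed pivalic anhydride attaches the Evans auxiliary that will control C3.

## Coupling and endgame

**Step 16**
Reactants: 16 (imide); 9 (benzyl bromide)
Product: 17 (R)-4-benzyl-3-{(2R)-2-[2,4-bis(MOMO)-3-prenylphenyl]-3-[2-(TBSO)-4-(MOMO)-3-prenylphenyl]propanoyl}oxazolidin-2-one
Conditions: NaHMDS, THF, −78 °C, 30 min; then 9 in THF, −78 → −40 °C, 3 h
Reagents that add atoms: none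
Why: Evans enolate alkylation forms the C3–C4 bond. The chelated (Z)-Na-enolate is attacked anti to the auxiliary benzyl group, setting C3 as (R) (CIP: acyl > aryl > CH2Ar).

**Step 17**
Reactants: 17
Product: 18 (2R)-2-[2,4-bis(MOMO)-3-prenylphenyl]-3-[2-(TBSO)-4-(MOMO)-3-prenylphenyl]propan-1-ol
Conditions: LiBH4, THF, H2O (1 equiv), 0 °C
Reagents that add atoms: none
Why: Reductive removal of the auxiliary gives the primary alcohol. The α-centre is not epimerised under these non-enolising conditions, and the auxiliary is recovered.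

**Step 18**
Reactants: 18
Product: 19 (2R)-2-[2,4-bis(MOMO)-3-prenylphenyl]-3-[2-hydroxy-4-(MOMO)-3-prenylphenyl]propan-1-ol
Conditions: TBAF, THF, 0 °C
Reagents that add atoms: none
Why: Fluoride removes only the aryl silyl ether, freeing O1. All three B-ring and A-ring MOM-protected oxygens stay masked, so the B-ring 2′-oxygen cannot close a dihydrobenzofuran.

**Step 19**
Reactants: 19
Product: 20 (3R)-7-MOMO-8-prenyl-3-[2,4-bis(MOMO)-3-prenylphenyl]chroman
Conditions: DIAD, PPh3, THF (0.01 M), 0 °C → rt
Reagents that add atoms: none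
Why: Intramolecular Mitsunobu etherification (6-exo SN2 at the primary carbon) closes the pyran ring. C3 is not involved, so its configuration is retained.

**Step 20**
Reactants: 20
Product: 21 Kanzonol X, (3R)-3-(2,4-dihydroxy-3-prenylphenyl)-8-prenylchroman-7-ol
Conditions: p-TsOH·H2O (1.5 equiv), MeOH, 45 °C, 8 h
Reagents that add atoms: none (MeOH leaves as CH2(OMe)2)
Why: Acid-catalysed methanolysis removes the three aryl MOM acetals. The mild acid and stoichiometry are chosen to avoid prenyl cyclisation onto the ortho phenols.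

## Compound list

| No. | Name | SMILES | Role |
|---|---|---|---|
| 1 | resorcinol | Oc1cccc(O)c1 | starting material |
| 2 | 2,4-dihydroxybenzaldehyde | O=Cc1ccc(O)cc1O | intermediate |
| 3 | 2-hydroxy-4-(methoxymethoxy)benzaldehyde | O=Cc1ccc(OCOC)cc1O | intermediate |
| 4 | 2-(allyloxy)-4-(methoxymethoxy)benzaldehyde | C=CCOc1cc(OCOC)ccc1C=O | intermediate |
| 5 | 3-allyl-2-hydroxy-4-(methoxymethoxy)benzaldehyde | C=CCc1c(OCOC)ccc(C=O)c1O | intermediate |
| 6 | 3-allyl-2-(TBSO)-4-(MOMO)benzaldehyde | C=CCc1c(OCOC)ccc(C=O)c1O[Si](C)(C)C(C)(C)C | intermediate |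
| 7 | 2-(TBSO)-4-(MOMO)-3-prenylbenzaldehyde | CC(C)=CCc1c(OCOC)ccc(C=O)c1O[Si](C)(C)C(C)(C)C | intermediate |
| 8 | [2-(TBSO)-4-(MOMO)-3-prenylphenyl]methanol | CC(C)=CCc1c(OCOC)ccc(CO)c1O[Si](C)(C)C(C)(C)C | intermediate |
| 9 | 2-(TBSO)-4-(MOMO)-3-prenylbenzyl bromide | CC(C)=CCc1c(OCOC)ccc(CBr)c1O[Si](C)(C)C(C)(C)C | intermediate |
| 10 | 1,3-bis(MOMO)benzene | COCOc1cccc(OCOC)c1 | intermediate |
| 11 | 2-prenyl-1,3-bis(MOMO)benzene | CC(C)=CCc1c(OCOC)cccc1OCOC | intermediate |
| 12 | 1-bromo-2,4-bis(MOMO)-3-prenylbenzene | CC(C)=CCc1c(OCOC)ccc(Br)c1OCOC | intermediate |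
| 13 | 2,4-bis(MOMO)-3-prenylbenzaldehyde | CC(C)=CCc1c(OCOC)ccc(C=O)c1OCOC | intermediate |
| 14 | 2,4-bis(MOMO)-3-prenylphenylacetonitrile | CC(C)=CCc1c(OCOC)ccc(CC#N)c1OCOC | intermediate |
| 15 | 2,4-bis(MOMO)-3-prenylphenylacetic acid | CC(C)=CCc1c(OCOC)ccc(CC(=O)O)c1OCOC | intermediate |
| 16 | (R)-4-benzyl-3-[2,4-bis(MOMO)-3-prenylphenylacetyl]oxazolidin-2-one | CC(C)=CCc1c(OCOC)ccc(CC(=O)N2C(=O)OC[C@H]2Cc2ccccc2)c1OCOC | intermediate |
| 17 | alkylated imide (2R) | O=C(N1C(=O)OC[C@H]1Cc1ccccc1)[C@@H](c1ccc(OCOC)c(CC=C(C)C)c1OCOC)Cc1ccc(OCOC)c(CC=C(C)C)c1O[Si](C)(C)C(C)(C)C | intermediate |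
| 18 | (2R)-diaryl propanol, aryl-OTBS | OC[C@@H](c1ccc(OCOC)c(CC=C(C)C)c1OCOC)Cc1ccc(OCOC)c(CC=C(C)C)c1O[Si](C)(C)C(C)(C)C | intermediate |
| 19 | (2R)-diaryl propanol, free phenol | OC[C@@H](c1ccc(OCOC)c(CC=C(C)C)c1OCOC)Cc1ccc(OCOC)c(CC=C(C)C)c1O | intermediate |
| 20 | (3R)-tris-MOM chroman | CC(C)=CCc1c(OCOC)ccc([C@@H]2COc3c(ccc(OCOC)c3CC=C(C)C)C2)c1OCOC | intermediate |
| 21 | Kanzonol X | CC(C)=CCc1c(O)ccc([C@@H]2COc3c(ccc(O)c3CC=C(C)C)C2)c1O | target |

**Totals:** 20 steps in all. The longest linear sequence is 13 steps (1–8, then 16–20); the other fragment branch (steps 9–15) has 7 steps.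

**Three steps most likely to fail**
1. **Step 16 (enolate alkylation).** The very electron-rich benzyl bromide 9 may ionise or decompose before it reacts, and diastereoselectivity with an α-aryl enolate may fall short. Fallback: change the bond-forming logic. Condense salicylaldehyde 5 (as its 2-OH/4-OMOM form) with acid 15 (Perkin) to a 3-arylcoumarin, do a catalytic asymmetric CuH conjugate reduction, then open the lactone with LiAlH4 to a phenol-alcohol like 19 and continue with the Mitsunobu closure.
2. **Step 11 (NBS bromination).** The prenyl alkene may compete, giving bromo-alkene or dibromide by-products. Fallback: make 13 by the branch-A sequence instead, avoiding electrophilic halogenation. That route is 2,4-dihydroxybenzaldehyde → 4-OMOM → 2-O-allyl → Claisen → 2-OMOM → cross-metathesis.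
3. **Step 20 (tri-MOM removal).** Acid may cyclise a prenyl group onto its ortho phenol to a 2,2-dimethylchroman, or leave the deprotection incomplete. Fallback: replace MOM with SEM from steps 2 and 9 onward, which still directs lithiation, so the final deprotection is fluoride-mediated and acid-free (TBAF, DMPU, 60 °C). The step-18 desilylation would then need TBAF at 0 °C to leave SEM intact.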